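**Reading time.** Read these flasks at 2.0 d, then at 8.0 d. Impurity and loading stay as given while substrate goes from 0.060 M to 0.60 M, so catalyst grows against a constant impurity.

all flasks: free catalyst 2 mol%; impurity 1.9 mM

| charge | substrate | temperature | remark | time |
|---|---|---|---|---|
| noon | 0.076 M | 65 °C | run made earlier |  |
| winter | 0.79 M | 76 °C | run made earlier |  |
| delta | 0.10 M | 70 °C |  | 2.0 d |
| alpha | 0.060 M | 70 °C |  | 2.0 d |
| epsilon | 0.20 M | 70 °C |  | 2.0 d |
| eta | 0.30 M | 70 °C |  | 2.0 d |
| theta | 0.60 M | 70 °C |  | 2.0 d |

- noon (time / h: product / %, substrate / %): 5.00: 0, 101; 10.0: 0, 100; 15.0: 0, 103; 20.0: 0, 99; 25.0: 2, 101; 30.0: 2, 101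
- winter (time / h: product / %, substrate / %): 2.50: 22, 76; 4.00: 28, 71; 6.00: 32, 67; 10.0: 38, 60; 15.0: 41, 55; 20.0: 43, 54; 30.0: 42, 52

(each reading ± 2 percentage points)

- the flasks by amount of product, in percent of the substrate charged, highest first, at 2.0 d (delta / alpha / epsilon / eta / theta)
- the same order at 8.0 d (delta / alpha / epsilon / eta / theta)
- the amount of product, in percent of the substrate charged of the flask you put first, at 2.0 d
- the amount of product, in percent of the substrate charged of the flask you put last, at 2.0 d

- the numbers in the tables scatter with a standard deviation of 2 percentage points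

**Two extremes.** Take noon as the poor end. It charges 1.52 mM of free catalyst, less than its 1.9 mM of impurity, and shows 2% product at 30.0 h. Take winter as the rich end. It charges 15.8 mM of free catalyst, more than its impurity, and shows 22% product at 2.50 h. Then it stops near 42%, with 52% substrate present. Noon ran colder than these flasks and winter hotter, so treat their rates as rough.

**Poisoned share.** Assume one impurity kills one catalyst. Use the poisoned share φ, for theta 15.8%: the impurity charged over the catalyst charged. Set the zero of the scale at equal charges, φ of one, which falls at 0.0950 M substrate. Noon stands at 125%, winter at 12.0%.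

**My reckoning.** Place delta, epsilon, eta and theta between those ends, and alpha beyond noon, the poor end. Alpha, at 158%, lies past the zero, so expect product near nothing. Delta, at 95.0%, keeps a sliver of catalyst, so expect a trickle. Epsilon, at 47.5%, and eta, at 31.7%, come next. Rank by rising φ at 2.0 d: theta first, near winter's stop, and alpha last. Winter stopped with substrate present, so leave first place at 8.0 d open.

**The forecast.** Reasoning that “The impurity seems to poison catalyst one-to-one”, the forecast gives theta > eta > epsilon > delta > alpha at 2.0 d and theta > eta > epsilon > delta > alpha at 8.0 d, with 42% and 1%, so it keeps theta first where I left that open.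

**The flasks.** They give theta > eta > epsilon > delta > alpha at 2.0 d, from 49.0% down to 0.0625%, and eta > epsilon > theta > delta > alpha at 8.0 d.

    substrate + free catalyst ⇌ catalyst intermediate A (K = 2.80 M⁻¹, k = 0.360 M⁻¹ min⁻¹, Ea = 65.0 kJ mol⁻¹, ΔH = −29.0 kJ mol⁻¹)
    catalyst intermediate A → catalyst intermediate B (k = 0.870 min⁻¹, Ea = 102 kJ mol⁻¹)
    catalyst intermediate B ⇌ free catalyst + product (K = 0.160 M, k = 0.150 min⁻¹, Ea = 100 kJ mol⁻¹, ΔH = −38.0 kJ mol⁻¹)
    free catalyst ⇌ dormant form (K = 5.20, k = 0.00360 min⁻¹, Ea = 107 kJ mol⁻¹, ΔH = −37.0 kJ mol⁻¹)
    product + catalyst intermediate B → spent catalyst A (k = 0.00920 M⁻¹ min⁻¹, Ea = 82.0 kJ mol⁻¹)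
    free catalyst + impurity → spent catalyst B (k = 500 M⁻¹ min⁻¹, Ea = 51.0 kJ mol⁻¹)
    (constants at 70 °C)

Theta holds 15.8% of its catalyst as spent catalyst B, against φ of 15.8%. At 2.0 d, theta's catalyst intermediate B passes on to free catalyst and product 55 times for each passage into spent catalyst A, by forward rates. Even so, spent catalyst A holds 61.4% of theta's catalyst, while product's half-life by that step, 130 d, is longer than the time. A further flask, like theta with 0.36 M substrate, has φ of 26.4%, holds 26.4% spent catalyst B and gives 46.6% product.

The earlier runs and the new flask are simulated for an exercise.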